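Hours are the unit to think in here. Divide the percent of mono adduct standing in a flask by the percent of bis adduct gained per hour and you get τ, a net turnover time of the mono adduct into bis adduct.

| flask | substrate | reagent | remark | time |
|---|---|---|---|---|
| summer | 0.50 M | 0.50 M | the very flask that is asked about, followed so far |  |
| midnight | 0.75 M | 0.50 M | run made earlier |  |
| flask | 0.50 M | 0.500 M |  | 12 h |

| run | time / h | bis adduct / % | mono adduct / % |
|---|---|---|---|
| summer | 0.417 | 0 | 7 |
| summer | 0.667 | 1 | 7 |
| summer | 1.00 | 5 | 7 |
| summer | 2.00 | 9 | 9 |
| summer | 3.00 | 12 | 2 |
| summer | 5.00 | 16 | 5 |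
| midnight | 1.00 | 2 | 6 |
| midnight | 1.50 | 3 | 8 |
| midnight | 2.50 | 7 | 6 |
| midnight | 4.00 | 10 | 2 |
| midnight | 8.00 | 12 | 3 |
| midnight | 12.0 | 13 | 3 |

(standard deviation of a reading: 1.5 percentage points)

- equivalents of reagent to substrate, everything else as given, that leave most bis adduct at 12 h
- the amount of bis adduct then, in percent of the substrate charged
- the amount of bis adduct with the amounts as given

- percent here means substrate units held: one side product counts as two
- the numbers in the tables scatter with a standard deviation of 1.5 percentage points
- steps under discussion: reagent + bis adduct -> triple product; mono adduct <-> isomer of the product; substrate + mono adduct -> side product; substrate <-> dormant form; substrate + reagent -> mono adduct; reagent + mono adduct -> bis adduct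

Does τ follow the substrate? From 1.00 h to 5.00 h the summer run gives τ = 2.09 h. From 1.00 h to 4.00 h the midnight run gives 2.06 h, with 1.50 times the substrate at the same reagent charge. With a scatter of 1.5 percentage points per reading I read these as one value, so in these two runs τ shows no dependence on the substrate charge.

Does τ hold? From 4.00 h to 12.0 h the midnight run gives 7.11 h, longer than its early value by a factor of 3.45, so I read its flat end as a slowing.

Where does the summer run get to? Starting from 16% at 5.00 h, with the mean of its last two mono adduct readings and that late τ, I reckon 19.4% of bis adduct at 12 h. The runs hold no reading of triple product, so I put no figure of my own on the best equivalents.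

The forecast gave 23%, above my figure, and 40% at 2.5 equiv, because “More reagent suppresses the side product”.

    reagent + bis adduct → triple product (k = 0.00350 M⁻¹ min⁻¹)
    mono adduct ⇌ isomer of the product (K = 3.50, k = 0.00170 min⁻¹)
    substrate + mono adduct → side product (k = 0.0290 M⁻¹ min⁻¹)
    substrate ⇌ dormant form (K = 1.60, k = 0.00640 min⁻¹)
    substrate + reagent → mono adduct (k = 0.00910 M⁻¹ min⁻¹)
    reagent + mono adduct → bis adduct (k = 0.0300 M⁻¹ min⁻¹)

The flask gives 18.1% of bis adduct at 12 h, and the best charge, 1.88 equiv, gives 24.6%, with 23.6% of triple product beside it. Between 6.00 h and 12.0 h this flask shows τ = 10.5 h, which is 5.02 times the early reading. In the neighbour flask, charged with 0.20 M of reagent, taking the final 2.02% of mono adduct as standing for 12 h against its 5.90% of bis adduct gives a rough τ of 4.12 h, which is 1.97 times the early reading.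

The earlier runs and the new flask stem from a simulated flask for substances that don't exist; the scatter is artificial.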